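**Retrosynthetic overview**
Ring B (C1, C2, C3, C4, C4a, C8a) would be cut at C1–C2 and C3–C4, giving a photoenol (hydroxy-o-quinodimethane) of a 2-benzylbenzaldehyde that holds both catechol rings, and a fumarate that already carries the (S)-malate ester.
Both benzene rings are bought; ring B is the only ring made, in one [4+2] step that forms two C–C bonds and sets C1 and C2 together.
The CH2CO2H arm of the malate, free in the target, would bind titanium as a carboxylate and act as a temporary tether (O–Ti–O2C, not in the target) that fixes regiochemistry, endo orientation and face; the malate is a built-in auxiliary that is never removed.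
The C4–OH left by the cycloaddition is the leaving group for C3=C4; all protecting groups are benzyl and leave by hydrogenolysis before the alkene exists.

Key step: step 6

Remark on the chemistry: the SMILES is read as the trans-(1R,2S)-1-aryl-1,2-dihydronaphthalene-2,3-dicarboxylic acid esterified at the C3 carboxyl by the hydroxyl of (S)-malic acid (locants C1–C8a refer to this ring system); mono-benzyl fumarate and 3,4-bis(benzyloxy)benzyl chloride are taken as catalogue compounds.

Step 1
Reactants: 1 3,4-bis(benzyloxy)benzaldehyde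
Product: 2 4,5-bis(benzyloxy)-2-bromobenzaldehyde
Conditions: Br2 (1.05 equiv), NaOAc, AcOH, 20 °C
Reagents that add atoms: bromine BrBr
Why: Electrophilic aromatic bromination should go to C6, para to the 3-benzyloxy group and ortho to the formyl group, the one alkoxy-activated position not flanked by two substituents; the acetate buffer protects the benzyl ethers from HBr.

Step 2
Reactants: 3 1,2-bis(benzyloxy)-4-(chloromethyl)benzene
Product: 4 2-[3,4-bis(benzyloxy)benzyl]-4,4,5,5-tetramethyl-1,3,2-dioxaborolane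
Conditions: B2pin2 (1.1 equiv), Pd(dba)2 (3 mol %), P(4-MeOC6H4)3 (6 mol %), KOAc, toluene, 50 °C
Reagents that add atoms: bis(pinacolato)diboron CC1(C)OB(OC1(C)C)B1OC(C)(C)C(C)(C)O1
Why: Palladium-catalysed Miyaura borylation of the benzylic chloride should give a benzylboronate that, unlike a benzylzinc or Grignard reagent, does not add to the aldehyde of 2 in the next step.

Step 3
Reactants: 2 4,5-bis(benzyloxy)-2-bromobenzaldehyde; 4 2-[3,4-bis(benzyloxy)benzyl]-4,4,5,5-tetramethyl-1,3,2-dioxaborolane
Product: 5 4,5-bis(benzyloxy)-2-[3,4-bis(benzyloxy)benzyl]benzaldehyde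
Conditions: Pd(OAc)2 (3 mol %), SPhos (6 mol %), K3PO4, toluene–H2O, 80 °C
Reagents that add atoms: none
Why: Suzuki–Miyaura sp2–sp3 cross-coupling should join the two protected catechol rings through the CH2 group that becomes C1 and leave the free aldehyde, the later C4, untouched.

Step 4
Reactants: 6 (S)-malic acid
Product: 8 (3S)-4-(benzyloxy)-3-hydroxy-4-oxobutanoic acid [(S)-malic acid 1-benzyl ester], via O-trifluoroacetylmalic anhydride 7 (not isolated)
Conditions: (CF3CO)2O, 0 °C to rt, evaporate; BnOH (2.5 equiv), rt; NaHCO3 extraction, then H+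
Reagents that add atoms: benzyl alcohol OCc1ccccc1
Why: Trifluoroacetic anhydride should give the O-trifluoroacetyl cyclic anhydride 7, which benzyl alcohol opens at the more electrophilic carbonyl beside the acyloxy group (regioselective anhydride alcoholysis, then loss of the trifluoroacetyl group by alcoholysis), so that only the carboxyl on the stereocentre is esterified and the CH2CO2H arm stays free; the stereocentre is not involved.

Step 5
Reactants: 8 (3S)-4-(benzyloxy)-3-hydroxy-4-oxobutanoic acid; 9 (2E)-4-(benzyloxy)-4-oxobut-2-enoic acid (mono-benzyl fumarate, 2.2 equiv)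
Product: 11 (3S)-4-(benzyloxy)-3-{[(2E)-4-(benzyloxy)-4-oxobut-2-enoyl]oxy}-4-oxobutanoic acid, via benzyl fumaroyl chloride 10 (not isolated)
Conditions: 9, (COCl)2, DMF (cat.), CH2Cl2, 0 °C to rt; then 8, pyridine, DMAP (5 mol %), CH2Cl2, 0 °C; pyridine–H2O, rt
Reagents that add atoms: none
Why: Esterification of the secondary alcohol with the acid chloride under pyridine/DMAP (nucleophilic acyl substitution) should give the mixed fumarate, and any mixed anhydride formed at the free acid is hydrolysed by the aqueous pyridine quench, which is why the chloride is used in excess.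

Step 6
Reactants: 5 4,5-bis(benzyloxy)-2-[3,4-bis(benzyloxy)benzyl]benzaldehyde; 11 (3S)-4-(benzyloxy)-3-{[(2E)-4-(benzyloxy)-4-oxobut-2-enoyl]oxy}-4-oxobutanoic acid (1.2 equiv)
Product: 14 2-benzyl 3-[(2S)-1-(benzyloxy)-3-carboxy-1-oxopropan-2-yl] (1R,2S,3R,4R)-6,7-bis(benzyloxy)-1-[3,4-bis(benzyloxy)phenyl]-4-hydroxy-1,2,3,4-tetrahydronaphthalene-2,3-dicarboxylate, via photoenol 12 (not isolated), via titanium carboxylate dienolate 13 (not isolated)
Conditions: 11, Ti(OiPr)4 (1.2 equiv), toluene, rt, 30 min; then 5, hν (366 nm), Ar, rt; aq. citric acid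
Reagents that add atoms: none
Why: Proposed new method: 366 nm light turns 5 into the (E,E)-hydroxy-o-quinodimethane 12 (photoenolization by intramolecular hydrogen abstraction), whose OH exchanges onto the titanium that already holds 11 as its carboxylate, so that in 13 a temporary C4–O–Ti–O2C link joins diene and dienophile and the [4+2] cycloaddition becomes intramolecular; the closest known reaction types are the Ti(OiPr)4-templated photoenolization/Diels–Alder reaction of 2-alkylbenzaldehydes, the cycloaddition of α-hydroxy-α'-aryl-o-quinodimethanes with fumarates of α-hydroxy esters, and metal-alkoxide-tethered Diels–Alder reactions. Ring B closes by a suprafacial endo [4+2] addition that forms C1–C2 and C3–C4 together inside a ten-membered titanacycle, the fumaroyl C=O beside C3 being bound to the same metal. Regiochemistry (malate-bearing alkene carbon to the oxygen-bearing terminus C4) and the endo place of that ester follow from the tether, and with the trans alkene the benzyl ester at C2 is then exo, which gives C1-aryl/C2-ester trans and C3-ester/C4-OH cis from the E,E-diene. The face is controlled by the (S)-malate centre: with its C–H turned to the benzo ring, only attack on the si,si face of the fumarate lets the CH2CO2 arm reach titanium, whereas on the other face this arm points away from the metal, so that C1 is R and C2 is S (C3 R and C4 R are erased in step 7). The step needs capture of the E-enol only, one regiochemistry and one face; the first is secured by the fast thermal return of the Z-enol to 5, the others by the carboxylate tether, which is lost as titanium dioxide on work-up.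

Step 7
Reactants: 14 2-benzyl 3-[(2S)-1-(benzyloxy)-3-carboxy-1-oxopropan-2-yl] (1R,2S,3R,4R)-6,7-bis(benzyloxy)-1-[3,4-bis(benzyloxy)phenyl]-4-hydroxy-1,2,3,4-tetrahydronaphthalene-2,3-dicarboxylate
Product: 16 (2S)-2-{[(1R,2S)-2-carboxy-1-(3,4-dihydroxyphenyl)-6,7-dihydroxy-1,2-dihydronaphthalene-3-carbonyl]oxy}butanedioic acid (target), via debenzylated tetralol triacid 15 (not isolated)
Conditions: H2 (1 atm), 10% Pd/C, THF, rt; filter under Ar; then CF3CO2H (5 vol %), 40 °C
Reagents that add atoms: none
Why: Catalytic hydrogenolysis should remove the four benzyl ethers and two benzyl esters under neutral conditions while C3–C4 is still saturated, and acid then ionises the p-hydroxybenzylic C4–OH (quinone-methide-like cation) so that E1 loss of the C3–H gives the conjugated C3=C4 ester; C1, C2 and the malate centre are not touched.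

**Compound list**
1 | 3,4-bis(benzyloxy)benzaldehyde | O=Cc1ccc(OCc2ccccc2)c(OCc2ccccc2)c1 | starting material
2 | 4,5-bis(benzyloxy)-2-bromobenzaldehyde | O=Cc1cc(OCc2ccccc2)c(OCc2ccccc2)cc1Br | intermediate
3 | 1,2-bis(benzyloxy)-4-(chloromethyl)benzene | ClCc1ccc(OCc2ccccc2)c(OCc2ccccc2)c1 | starting material
4 | 2-[3,4-bis(benzyloxy)benzyl]-4,4,5,5-tetramethyl-1,3,2-dioxaborolane | CC1(C)OB(Cc2ccc(OCc3ccccc3)c(OCc3ccccc3)c2)OC1(C)C | intermediate
5 | 4,5-bis(benzyloxy)-2-[3,4-bis(benzyloxy)benzyl]benzaldehyde | O=Cc1cc(OCc2ccccc2)c(OCc2ccccc2)cc1Cc1ccc(OCc2ccccc2)c(OCc2ccccc2)c1 | intermediate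
6 | (S)-malic acid | OC(=O)C[C@H](O)C(=O)O | starting material
7 | (3S)-2,5-dioxooxolan-3-yl trifluoroacetate (O-trifluoroacetylmalic anhydride) | O=C1C[C@H](OC(=O)C(F)(F)F)C(=O)O1 | intermediate
8 | (3S)-4-(benzyloxy)-3-hydroxy-4-oxobutanoic acid | OC(=O)C[C@H](O)C(=O)OCc1ccccc1 | intermediate
9 | (2E)-4-(benzyloxy)-4-oxobut-2-enoic acid (mono-benzyl fumarate) | OC(=O)/C=C/C(=O)OCc1ccccc1 | starting material
10 | benzyl (2E)-4-chloro-4-oxobut-2-enoate | O=C(Cl)/C=C/C(=O)OCc1ccccc1 | intermediate
11 | (3S)-4-(benzyloxy)-3-{[(2E)-4-(benzyloxy)-4-oxobut-2-enoyl]oxy}-4-oxobutanoic acid | OC(=O)C[C@H](OC(=O)/C=C/C(=O)OCc1ccccc1)C(=O)OCc1ccccc1 | intermediate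
12 | (E)-{(6E)-3,4-bis(benzyloxy)-6-[3,4-bis(benzyloxy)benzylidene]cyclohexa-2,4-dien-1-ylidene}methanol (E,E-photoenol of 5) | O/C=C1\C=C(OCc2ccccc2)C(OCc2ccccc2)=C/C1=C\c1ccc(OCc2ccccc2)c(OCc2ccccc2)c1 | intermediate
13 | diisopropoxytitanium species that carries 12 as enolate and 11 as carboxylate | CC(C)O[Ti](OC(C)C)(O/C=C1\C=C(OCc2ccccc2)C(OCc2ccccc2)=C/C1=C\c1ccc(OCc2ccccc2)c(OCc2ccccc2)c1)OC(=O)C[C@H](OC(=O)/C=C/C(=O)OCc1ccccc1)C(=O)OCc1ccccc1 | intermediate
14 | 2-benzyl 3-[(2S)-1-(benzyloxy)-3-carboxy-1-oxopropan-2-yl] (1R,2S,3R,4R)-6,7-bis(benzyloxy)-1-[3,4-bis(benzyloxy)phenyl]-4-hydroxy-1,2,3,4-tetrahydronaphthalene-2,3-dicarboxylate | OC(=O)C[C@H](OC(=O)[C@H]1[C@@H](O)c2cc(OCc3ccccc3)c(OCc3ccccc3)cc2[C@@H](c2ccc(OCc3ccccc3)c(OCc3ccccc3)c2)[C@@H]1C(=O)OCc1ccccc1)C(=O)OCc1ccccc1 | intermediate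
15 | (2S)-2-({[(1R,2S,3R,4R)-2-carboxy-1-(3,4-dihydroxyphenyl)-4,6,7-trihydroxy-1,2,3,4-tetrahydronaphthalen-3-yl]carbonyl}oxy)butanedioic acid (locants as in 14) | OC(=O)C[C@H](OC(=O)[C@H]1[C@@H](O)c2cc(O)c(O)cc2[C@@H](c2ccc(O)c(O)c2)[C@@H]1C(=O)O)C(=O)O | intermediate
16 | (2S)-2-{[(1R,2S)-2-carboxy-1-(3,4-dihydroxyphenyl)-6,7-dihydroxy-1,2-dihydronaphthalene-3-carbonyl]oxy}butanedioic acid | O=C(O)C[C@H](OC(=O)C1=Cc2cc(O)c(O)cc2[C@@H](c2ccc(O)c(O)c2)[C@@H]1C(=O)O)C(=O)O | target

**Step count and risks**
Total step count: 7. Longest linear sequence: 4 steps (steps 1, 3, 6, 7).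

Steps most likely to fail:

Step 6 (proposed new method). The carboxylate may not stay on the titanium that carries the dienolate (aggregation of titanium carboxylates, or protonation of the photoenol by free acid). The cycloaddition would then run untethered and lose regio- and facial selectivity. The fallback uses known chemistry, sets out from 5 and comes back at 16. Compound 5 and commercial di-tert-butyl fumarate would react in the known enantioselective photoenolization/Diels–Alder reaction with Ti(OiPr)4 and a TADDOL-type diol ligand, the ligand enantiomer being chosen for si-face attack. This should give di-tert-butyl (1R,2S,3R,4R)-6,7-bis(benzyloxy)-1-[3,4-bis(benzyloxy)phenyl]-4-hydroxy-1,2,3,4-tetrahydronaphthalene-2,3-dicarboxylate F1, for which regiochemistry is no issue. CF3CO2H would cleave both esters and dehydrate to (1R,2S)-6,7-bis(benzyloxy)-1-[3,4-bis(benzyloxy)phenyl]-1,2-dihydronaphthalene-2,3-dicarboxylic acid F2. One equivalent of CsHCO3 in DMF would then allow alkylation at the less hindered conjugated C3 carboxylate (the C2 acid is flanked by the aryl-bearing C1). The alkylating agent is dibenzyl (2R)-2-{[(trifluoromethyl)sulfonyl]oxy}butanedioate F3, made from commercial dibenzyl (R)-malate and triflic anhydride, and it reacts with inversion (SN2). The product would be (1R,2S)-6,7-bis(benzyloxy)-1-[3,4-bis(benzyloxy)phenyl]-3-({[(2S)-1,4-bis(benzyloxy)-1,4-dioxobutan-2-yl]oxy}carbonyl)-1,2-dihydronaphthalene-2-carboxylic acid F4. BCl3 with pentamethylbenzene at −78 to 0 °C would remove the six benzyl groups to give 16.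

Step 7. Hydrogenolysis of the activated benzylic C4–O bond, or early dehydration followed by hydrogenation of the new C3=C4 bond, would lead to over-reduced tetralins. The fallback sets out from 14 and comes back at 16, with the order reversed and no hydrogen used. Acid-catalysed dehydration (TsOH, toluene, 40 °C) would give (3S)-4-(benzyloxy)-3-({[(1R,2S)-6,7-bis(benzyloxy)-2-[(benzyloxy)carbonyl]-1-[3,4-bis(benzyloxy)phenyl]-1,2-dihydronaphthalen-3-yl]carbonyl}oxy)-4-oxobutanoic acid F5. Debenzylation with BCl3 and pentamethylbenzene at −78 to 0 °C, a Lewis-acid method that leaves the alkene alone, would then give 16.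

Step 5. The free carboxylic acid of 8 competes for the acid chloride, and self-condensation of 8 through its mixed anhydride would consume material. The fallback sets out from 6 and 9 (as its chloride 10) and comes back at 11, with the order of ester formation inverted. (S)-Malic acid 6 would be acylated with two equivalents of 10, one serving as dehydrating agent as in the classical reaction of malic acid with acid chlorides. This should give (3S)-2,5-dioxooxolan-3-yl benzyl (2E)-but-2-enedioate F6. Benzyl alcohol would open this anhydride at the carbonyl beside the acyloxy group, the known regiochemistry of O-acylmalic anhydride alcoholysis, to give 11.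

**Further compounds**
F1 | step 6 | di-tert-butyl (1R,2S,3R,4R)-6,7-bis(benzyloxy)-1-[3,4-bis(benzyloxy)phenyl]-4-hydroxy-1,2,3,4-tetrahydronaphthalene-2,3-dicarboxylate | CC(C)(C)OC(=O)[C@H]1[C@@H](O)c2cc(OCc3ccccc3)c(OCc3ccccc3)cc2[C@@H](c2ccc(OCc3ccccc3)c(OCc3ccccc3)c2)[C@@H]1C(=O)OC(C)(C)C
F2 | step 6 | (1R,2S)-6,7-bis(benzyloxy)-1-[3,4-bis(benzyloxy)phenyl]-1,2-dihydronaphthalene-2,3-dicarboxylic acid | OC(=O)C1=Cc2cc(OCc3ccccc3)c(OCc3ccccc3)cc2[C@@H](c2ccc(OCc3ccccc3)c(OCc3ccccc3)c2)[C@@H]1C(=O)O
F3 | step 6 | dibenzyl (2R)-2-{[(trifluoromethyl)sulfonyl]oxy}butanedioate | O=C(OCc1ccccc1)C[C@@H](OS(=O)(=O)C(F)(F)F)C(=O)OCc1ccccc1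
F4 | step 6 | (1R,2S)-6,7-bis(benzyloxy)-1-[3,4-bis(benzyloxy)phenyl]-3-({[(2S)-1,4-bis(benzyloxy)-1,4-dioxobutan-2-yl]oxy}carbonyl)-1,2-dihydronaphthalene-2-carboxylic acid | O=C(OCc1ccccc1)C[C@H](OC(=O)C1=Cc2cc(OCc3ccccc3)c(OCc3ccccc3)cc2[C@@H](c2ccc(OCc3ccccc3)c(OCc3ccccc3)c2)[C@@H]1C(=O)O)C(=O)OCc1ccccc1
F5 | step 7 | (3S)-4-(benzyloxy)-3-({[(1R,2S)-6,7-bis(benzyloxy)-2-[(benzyloxy)carbonyl]-1-[3,4-bis(benzyloxy)phenyl]-1,2-dihydronaphthalen-3-yl]carbonyl}oxy)-4-oxobutanoic acid | OC(=O)C[C@H](OC(=O)C1=Cc2cc(OCc3ccccc3)c(OCc3ccccc3)cc2[C@@H](c2ccc(OCc3ccccc3)c(OCc3ccccc3)c2)[C@@H]1C(=O)OCc1ccccc1)C(=O)OCc1ccccc1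
F6 | step 5 | (3S)-2,5-dioxooxolan-3-yl benzyl (2E)-but-2-enedioate | O=C1C[C@H](OC(=O)/C=C/C(=O)OCc2ccccc2)C(=O)O1
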